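**Plan**

1. Retrosynthesis cuts, in order: the C8–O ester bond (epoxy acid off); C1–OMe and C10–H (methanol off a C1=C10 enone); C2–C3 of the ten-membered ring by a retro-Cope step that re-forms C5–C10; then, on the cyclohexanone, C10–vinyl, C5–isopropenyl, the lactone C6–O bond and C8–O, back to (S)-carvone.
2. Enabling feature: the β-methoxy ketone C1(OMe)–C10(H)–C9(=O) is a masked C1=C10 enone. With C4=C5 it makes the ten-membered ring a cyclodeca-1,5-diene (C10=C1–C2–C3–C4=C5) whose C5···C10 gap spans the six ring atoms C5–C6–C7–C8–C9–C10 of a carvone-type ring.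
3. Forward ring order: the six-membered ring comes from carvone, the γ-lactone is closed onto C6, the ten-membered ring arises by Cope ring expansion, and the epoxy ester goes on last.
4. Stereochemistry: C7 from (S)-carvone; C8 by Rubottom oxidation anti to the C7 substituent; C6 by intramolecular SN2 lactonisation (cis); C11 by base equilibration; C5/C10 trans by anti conjugate addition and anti aldol (erased in the Cope step, returned as the 4E and 1(10)E alkenes); C1 and C10 by methanol addition to the outer face of the E-enone; the oxirane by Sharpless epoxidation with D-(−)-diethyl tartrate.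
5. Numbering used for every compound: C1 CH–OMe, C2, C3, C4(Me)=C5, C6 lactone O–CH, C7, C8 CH–O-acyl, C9 C=O, C10 CH–Me, C11/C12 lactone CHMe/C=O.

Key step: step 10

Remark: compounds 4 to 9 are carried as mixtures of the two C11 epimers; step 6 makes them converge on the configuration of the target.

**Route**

Step 1
Reactants: 1 (S)-carvone
Product: 3 (5R,6R)-6-(tert-butyldimethylsilyloxy)carvone, via silyl dienol ether 2 (not isolated)
Conditions: LiN(i-Pr)2, THF, −78 °C; TBSOTf, −78 to 0 °C; then mCPBA, hexane, −15 °C
Reagents that add atoms: tert-butyldimethylsilyl triflate, CC(C)(C)[Si](C)(C)OS(=O)(=O)C(F)(F)F; mCPBA, OOC(=O)c1cccc(Cl)c1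
Why: Rubottom oxidation of the kinetic cross-conjugated silyl dienol ether, in which the peracid attacks the enol ether bond anti to the neighbouring isopropenyl group and the silyl group migrates to the new oxygen, so the C8 silyl ether is trans to the C7 substituent.

Step 2
Reactants: 3 (5R,6R)-6-(tert-butyldimethylsilyloxy)carvone
Product: 4 side-chain epoxide of 3 (both epimers at the oxirane carbon, the future C11)
Conditions: mCPBA, CH2Cl2, 0 °C
Reagents that add atoms: mCPBA, OOC(=O)c1cccc(Cl)c1
Why: Prilezhaev epoxidation that selects the electron-rich 1,1-disubstituted alkene over the electron-poor enone double bond; the new centre is formed unselectively, which is harmless because it is equilibrated in step 6.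

Step 3
Reactants: 4 side-chain epoxide
Product: 5 2-[6-(tert-butyldimethylsilyloxy)-4-methyl-5-oxocyclohex-3-en-1-yl]propanal (C11 epimers)
Conditions: BF3·OEt2 (0.3 equiv), CH2Cl2, −78 °C
Reagents that add atoms: none
Why: Meinwald rearrangement, in which the Lewis acid opens the 2,2-disubstituted oxirane at its tertiary carbon and a 1,2-hydride shift from the CH2 group gives the α-branched aldehyde (C12) without touching the ring stereocentres.

Step 4
Reactants: 5 enone aldehyde
Product: 6 2-[6-(tert-butyldimethylsilyloxy)-4-methyl-5-oxocyclohex-3-en-1-yl]propanoic acid (C11 epimers)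
Conditions: NaClO2, NaH2PO4, 2-methyl-2-butene, t-BuOH–H2O, 23 °C
Reagents that add atoms: NaClO2 (sodium chlorite), [Na+].[O-]Cl=O
Why: Pinnick oxidation, which converts the aldehyde to the acid under buffered conditions that leave the enone, the silyl ether and the α-ketol carbon alone.

Step 5
Reactants: 6 enone acid
Product: 9 cis-fused enone lactone (C11 epimers), via bis-silyl dienol ether 7 (not isolated), via bromo enone silyl ester 8 (not isolated)
Conditions: TBSOTf, Et3N, CH2Cl2, 0 °C; NBS, THF, −78 °C; then KHCO3, THF–H2O, 23 °C
Reagents that add atoms: none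
Why: Soft enolisation should run toward C6 because C8 is a hindered tertiary α-siloxy carbon, NBS then brominates the linear dienol ether at its γ-carbon C6 (γ-halogenation of cyclohexenone dienol ethers), and the carboxylate freed by bicarbonate displaces the allylic bromide in a 5-exo-tet SN2 reaction that can only give the cis-fused γ-lactone with C6–O on the face of the C7 side chain, a wrongly configured bromide being corrected by bromide exchange.

Step 6
Reactants: 9 cis-fused enone lactone (C11 epimers)
Product: 10 (3S,3aS,4R,7aS)-4-(tert-butyldimethylsilyloxy)-3,6-dimethyl-3,3a,4,7a-tetrahydro-1-benzofuran-2,5-dione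
Conditions: DBU, toluene, 80 °C
Reagents that add atoms: none
Why: Base-mediated α-epimerisation of a lactone, expected to settle on the epimer with the C11 methyl on the convex face of the cis-fused bicycle (anti to C8) and with the C8 silyl ether trans to the lactone, which are the configurations of the target.

Step 7
Reactants: 11 benzeneselenenyl chloride; 12 ethyl vinyl ether
Product: 14 (phenylseleno)acetaldehyde, via α-chloro ether 13 (not isolated)
Conditions: CH2Cl2, −78 °C; then H2O, NaHCO3, 0 °C; used fresh
Reagents that add atoms: water, O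
Why: Electrophilic selenenylation of the enol ether puts selenium on the terminal carbon because chloride is captured at the oxocarbenium carbon, and the α-chloro ether is hydrolysed to the aldehyde by aqueous bicarbonate; no stereocentre is involved.

Step 8
Reactants: 10 enone lactone; 15 isopropenylmagnesium bromide; 14 (phenylseleno)acetaldehyde
Product: 17 aldol adduct carrying the C5 isopropenyl group plus the C10 1-hydroxy-2-(phenylseleno)ethyl group (both carbinol epimers), via magnesium enolate 16 (not isolated)
Conditions: 15 added slowly, CuBr·SMe2 (0.2 equiv), THF, −78 °C; then 14, −78 °C; aqueous NH4Cl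
Reagents that add atoms: none
Why: Copper-catalysed conjugate addition of the Grignard reagent should deliver the isopropenyl group to C5 on the convex face, anti to the C6 oxygen, and the regiospecific magnesium enolate is then trapped at C10 by an aldol addition from the face opposite the new C5 substituent, so the two future alkenyl groups are trans; the carbinol centre is erased in step 9.

Step 9
Reactants: 17 aldol adduct
Product: 18 (3S,3aS,4R,6R,7R,7aS)-4-(tert-butyldimethylsilyloxy)-6-ethenyl-3,6-dimethyl-7-(prop-1-en-2-yl)hexahydro-1-benzofuran-2,5-dione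
Conditions: MsCl, Et3N, CH2Cl2, 0 to 23 °C
Reagents that add atoms: none
Why: Mesylation of the β-hydroxy selenide triggers the stereospecific anti elimination through a seleniranium ion (the selenium-based vinylation of ketone enolates), unveiling the vinyl group on the quaternary C10 without touching any stereocentre.

Step 10
Reactants: 18 trans-2-methyl-2-vinyl-3-isopropenylcyclohexanone lactone
Product: 19 (1(10)E,4E)-8-(tert-butyldimethylsilyloxy)-9-oxogermacra-1(10),4-dien-6,12-olide (C6, C7, C8 and C11 as in the target)
Conditions: degassed mesitylene, trace BHT, base-washed sealed tube, 180 °C; 19 separated by chromatography and recovered 18 heated again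
Reagents that add atoms: none
Why: Heating sets up the concerted [3,3] sigmatropic (Cope) equilibrium between the trans-1,2-dialkenylcyclohexanone 18 and the cyclodeca-1(10),4-dienone 19, the closest known reaction type being the thermal elemane–germacrane interconversion of sesquiterpenoids. The ten-membered carbocycle is closed by ring expansion: C2 of the vinyl group bonds to C3 of the isopropenyl group while the C5–C10 bond of the six-membered ring breaks, so no open-chain cyclisation is involved. No stereocentre is created; C5 and C10 become trigonal and both new alkenes should come out E because the two alkenyl groups are trans and react through the chair transition state in which they are diequatorial, with C6 and C9 in equatorial sites of that chair. The selectivity needed is thermodynamic, and what the substrate offers is conjugation of the new C1=C10 alkene with the C9 ketone together with relief of the 1,3-diaxial crowding that either chair of the fully substituted cyclohexanone must carry (C8 silyl ether against C10 methyl, or C6 oxygen against C10 vinyl). The position of the equilibrium cannot be predicted with confidence, so unchanged 18 is separated and resubmitted. C6, C7, C8 and C11 are spectators and keep their configuration.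

Step 11
Reactants: 19 E,E-dienone lactone
Product: 20 1-methoxy-8-(tert-butyldimethylsilyloxy)-9-oxogermacr-4-en-6,12-olide (all six ring stereocentres as in the target)
Conditions: NaOMe (0.1 equiv), MeOH, −20 to 0 °C; AcOH quench at −20 °C
Reagents that add atoms: methanol, CO
Why: Oxa-Michael addition of methoxide to the strained E-enone followed by protonation of the C10 enolate, in which nucleophile and proton should both arrive on the exposed outer face of the ring alkene (a net syn addition across the E double bond, which is the C1/C10 relationship of the target), the outer face being fixed by the conformation that C6, C7 and C8 impose on the ring; the target is itself the formal methanol adduct of this dienone.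

Step 12
Reactants: 20 methanol adduct
Product: 21 8-hydroxy-1-methoxy-9-oxogermacr-4-en-6,12-olide (stereocentres as in the target)
Conditions: HF·pyridine, pyridine, THF, 0 to 23 °C
Reagents that add atoms: none
Why: Fluoride cleavage of the silyl ether under weakly acidic buffered conditions, chosen so that the methanol addition is not reversed and C8 and C10 are not epimerised.

Step 13
Reactants: 22 tiglic acid
Product: 23 (E)-2-methylbut-2-en-1-ol
Conditions: LiAlH4, Et2O, 0 °C
Reagents that add atoms: none
Why: Hydride reduction of the carboxylic acid to the allylic alcohol, with the E geometry untouched and conjugate reduction avoided at 0 °C.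

Step 14
Reactants: 23 (E)-2-methylbut-2-en-1-ol
Product: 24 (2R,3R)-2,3-epoxy-2-methylbutan-1-ol
Conditions: Ti(OiPr)4 (cat.), D-(−)-diethyl tartrate (cat.), t-BuOOH, 4 Å molecular sieves, CH2Cl2, −20 °C
Reagents that add atoms: tert-butyl hydroperoxide, CC(C)(C)OO
Why: Sharpless asymmetric epoxidation sets both oxirane stereocentres; E-2-methyl allylic alcohols give the (2S,3S)-epoxy alcohols with L-(+)-tartrate, so the D-(−)-ester is chosen for the (2R,3R) enantiomer.

Step 15
Reactants: 24 (2R,3R)-2,3-epoxy-2-methylbutan-1-ol
Product: 25 (2S,3R)-2,3-dimethyloxirane-2-carboxylic acid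
Conditions: RuCl3·xH2O (cat.), NaIO4, MeCN–EtOAc–H2O, 0 to 23 °C
Reagents that add atoms: water, O; NaIO4 (sodium periodate, terminal oxidant through RuO4), [Na+].[O-]I(=O)(=O)=O
Why: RuO4 generated in the flask oxidises the primary alcohol through the aldehyde hydrate to the acid without opening the oxirane (the usual route from 2,3-epoxy alcohols to glycidic acids); the C2 descriptor changes from R to S only because the carboxyl group outranks C3.

Step 16
Reactants: 21 C8 alcohol; 25 (2S,3R)-2,3-dimethyloxirane-2-carboxylic acid
Product: 27 target CNP0145898.1, via mixed anhydride 26 (not isolated)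
Conditions: 2,4,6-trichlorobenzoyl chloride, Et3N, THF, 23 °C; then 21, DMAP, toluene, 23 °C
Reagents that add atoms: none
Why: Yamaguchi esterification, in which the hindered epoxy acid is activated as the mixed trichlorobenzoic anhydride and transferred by DMAP to the secondary C8 alcohol with retention, under conditions mild enough for the β-methoxy ketone, the lactone and the oxirane.

**Compound list**

1 | (S)-carvone | CC1=CC[C@@H](CC1=O)C(C)=C | starting material
2 | tert-butyldimethylsilyl dienol ether of (S)-carvone (silyloxy on C9, double bonds C8=C9 and C10=C5) | CC1=CC[C@H](C(C)=C)C=C1O[Si](C)(C)C(C)(C)C | intermediate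
3 | (5R,6R)-6-(tert-butyldimethylsilyloxy)-2-methyl-5-(prop-1-en-2-yl)cyclohex-2-en-1-one (C8 silyl ether trans to the C7 isopropenyl group) | CC1=CC[C@H](C(C)=C)[C@@H](O[Si](C)(C)C(C)(C)C)C1=O | intermediate
4 | 3 with the isopropenyl group epoxidised, 5-(2-methyloxiran-2-yl) enone, both epimers at the oxirane carbon, ring centres as in 3 | CC1=CC[C@H](C2(C)CO2)[C@@H](O[Si](C)(C)C(C)(C)C)C1=O | intermediate
5 | 2-[6-(tert-butyldimethylsilyloxy)-4-methyl-5-oxocyclohex-3-en-1-yl]propanal, ring centres as in 3, both C11 epimers | CC1=CC[C@H](C(C)C=O)[C@@H](O[Si](C)(C)C(C)(C)C)C1=O | intermediate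
6 | 2-[6-(tert-butyldimethylsilyloxy)-4-methyl-5-oxocyclohex-3-en-1-yl]propanoic acid, ring centres as in 3, both C11 epimers | CC1=CC[C@H](C(C)C(=O)O)[C@@H](O[Si](C)(C)C(C)(C)C)C1=O | intermediate
7 | bis-silylated form of 6: tert-butyldimethylsilyl ester and linear tert-butyldimethylsilyl dienol ether (C9–OSi, C9=C10, C5=C6) | CC1=C(O[Si](C)(C)C(C)(C)C)[C@H](O[Si](C)(C)C(C)(C)C)[C@@H](C(C)C(=O)O[Si](C)(C)C(C)(C)C)C=C1 | intermediate
8 | 6-bromo enone tert-butyldimethylsilyl ester (bromine on C6, expected mainly trans to the C7 side chain) | CC1=CC(Br)[C@H](C(C)C(=O)O[Si](C)(C)C(C)(C)C)[C@@H](O[Si](C)(C)C(C)(C)C)C1=O | intermediate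
9 | cis-fused enone lactone, 4-(tert-butyldimethylsilyloxy)-3,6-dimethyl-3,3a,4,7a-tetrahydro-1-benzofuran-2,5-dione, both C11 epimers | CC1=C[C@@H]2OC(=O)C(C)[C@@H]2[C@@H](O[Si](C)(C)C(C)(C)C)C1=O | intermediate
10 | (3S,3aS,4R,7aS)-4-(tert-butyldimethylsilyloxy)-3,6-dimethyl-3,3a,4,7a-tetrahydro-1-benzofuran-2,5-dione (6S,7S,8R,11S in target numbering) | CC1=C[C@@H]2OC(=O)[C@@H](C)[C@@H]2[C@@H](O[Si](C)(C)C(C)(C)C)C1=O | intermediate
11 | benzeneselenenyl chloride | Cl[Se]c1ccccc1 | starting material
12 | ethyl vinyl ether | C=COCC | starting material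
13 | 1-chloro-1-ethoxy-2-(phenylseleno)ethane | CCOC(Cl)C[Se]c1ccccc1 | intermediate
14 | (phenylseleno)acetaldehyde | O=CC[Se]c1ccccc1 | intermediate
15 | isopropenylmagnesium bromide | C=C(C)[Mg]Br | starting material
16 | bromomagnesium enolate (C9–OMgBr, C9=C10) of the 5-isopropenyl lactone ketone, isopropenyl anti to C6–O | CC1=C(O[Mg]Br)[C@H](O[Si](C)(C)C(C)(C)C)[C@H]2[C@H](C)C(=O)O[C@H]2[C@@H]1C(C)=C | intermediate
17 | lactone ketone with C5 isopropenyl (trans to C6–O) and C10 bearing methyl and 1-hydroxy-2-(phenylseleno)ethyl (trans to isopropenyl), both carbinol epimers | OC(C[Se]c2ccccc2)[C@@]1(C)C(=O)[C@H](O[Si](C)(C)C(C)(C)C)[C@H]3[C@H](C)C(=O)O[C@H]3[C@@H]1C(C)=C | intermediate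
18 | (3S,3aS,4R,6R,7R,7aS)-4-(tert-butyldimethylsilyloxy)-6-ethenyl-3,6-dimethyl-7-(prop-1-en-2-yl)hexahydro-1-benzofuran-2,5-dione (Cope precursor) | C=C[C@@]1(C)C(=O)[C@H](O[Si](C)(C)C(C)(C)C)[C@H]2[C@H](C)C(=O)O[C@H]2[C@@H]1C(C)=C | intermediate
19 | (1(10)E,4E)-8-(tert-butyldimethylsilyloxy)-9-oxogermacra-1(10),4-dien-6,12-olide, C6, C7, C8, C11 as in 27 (Cope product) | C/C1=C\CC/C(C)=C/[C@@H]2OC(=O)[C@@H](C)[C@@H]2[C@@H](O[Si](C)(C)C(C)(C)C)C1=O | intermediate
20 | (4E)-8-(tert-butyldimethylsilyloxy)-1-methoxy-9-oxogermacr-4-en-6,12-olide, ring stereocentres as in 27 | CO[C@H]1CC/C(C)=C/[C@@H]2OC(=O)[C@@H](C)[C@@H]2[C@@H](O[Si](C)(C)C(C)(C)C)C(=O)[C@H]1C | intermediate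
21 | (4E)-8-hydroxy-1-methoxy-9-oxogermacr-4-en-6,12-olide, ring stereocentres as in 27 | CO[C@H]1CC/C(C)=C/[C@@H]2OC(=O)[C@@H](C)[C@@H]2[C@@H](O)C(=O)[C@H]1C | intermediate
22 | tiglic acid | C/C=C(\C)C(=O)O | starting material
23 | (E)-2-methylbut-2-en-1-ol | C/C=C(\C)CO | intermediate
24 | (2R,3R)-2,3-epoxy-2-methylbutan-1-ol | OC[C@@]1(C)O[C@@H]1C | intermediate
25 | (2S,3R)-2,3-dimethyloxirane-2-carboxylic acid | OC(=O)[C@@]1(C)O[C@@H]1C | intermediate
26 | mixed anhydride of 25 with 2,4,6-trichlorobenzoic acid | O=C(OC(=O)c1c(Cl)cc(Cl)cc1Cl)[C@@]2(C)O[C@@H]2C | intermediate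
27 | CNP0145898.1: (1S,4E,6S,7S,8R,10S,11S)-1-methoxy-9-oxogermacr-4-en-6,12-olid-8-yl (2S,3R)-2,3-dimethyloxirane-2-carboxylate | CO[C@H]1CC/C(C)=C/[C@@H]2OC(=O)[C@@H](C)[C@@H]2[C@@H](OC(=O)[C@@]2(C)O[C@@H]2C)C(=O)[C@H]1C | target

**Step count and risks**

Total: 16 steps. Longest linear sequence: 12 steps (steps 1 to 6, 8 to 12 and 16); step 7 and steps 13 to 15 are side branches.

The three steps most likely to fail:

1. Step 10. The equilibrium may lie far on the side of the six-membered isomer, so that each heating cycle returns little dienone, and the dienone may cyclise transannularly on acidic surfaces. The fallback removes the dienone from the equilibrium as it forms. Compound 18 would be heated (toluene, sealed tube, about 170 °C) with thiophenol and a catalytic amount of i-Pr2NEt. Thia-Michael addition to the enone is far more downhill than the Cope back-reaction and should give the 1-phenylthio-9-ketone F1 (C1 and C10 epimers, both usable). NaIO4 in aqueous methanol oxidises sulfur only, giving the sulfoxide F2. NaOMe in methanol at 0 °C then expels benzenesulfenate by E1cB from the C10 enolate, and the liberated enone takes up methanol in the same flask. The sequence rejoins the route at 20 without the free dienone ever being held at the temperature at which it reverts.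

2. Step 8. The organocopper intermediate at C5 may expel the C6 carboxylate (reductive opening of the γ-acyloxy enone) faster than it forms the C–C bond, and the hindered enolate may be protonated by the aldehyde instead of adding to it. The fallback takes the leaving group out of the enone before the addition. Compound 10 would be opened with LiOH (THF–H2O, 0 °C) and silylated with Et3SiCl and imidazole in DMF to the bis(triethylsilyl) seco derivative F3 (C6 silyl ether, silyl ester). Conjugate addition anti to a γ-silyloxy group is dependable, and the same addition and aldol sequence would give the aldol adduct F4. MsCl and Et3N then give the divinyl compound F5. Pyridinium p-toluenesulfonate in aqueous methanol removes both triethylsilyl groups, and the cis hydroxy acid closes to the lactone, rejoining the route at 18.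

3. Step 11. Stereocontrol may be lost: the C1 face may be attacked unselectively, C10 and C8 may equilibrate through their enolates, or the addition may reverse. The fallback avoids an equilibrating alkoxide. Compound 19 would be epoxidised under Weitz–Scheffer conditions (t-BuOOH, DBU, CH2Cl2, 0 °C), again on the outer face, to the 1,10-epoxy ketone F6. Reductive opening of the C10–O bond with the selenoborate made from (PhSe)2 and NaBH4 in ethanol and acetic acid gives the 1-hydroxy ketone F7, with C10 set by kinetic protonation. O-Methylation with Me3OBF4 and 1,8-bis(dimethylamino)naphthalene in CH2Cl2 then rejoins the route at 20.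

Further compounds
F1 | step 10 | 1-phenylthio adduct of 19: 8-(tert-butyldimethylsilyloxy)-9-oxo-1-(phenylthio)germacr-4-en-6,12-olide, C1 and C10 epimers | c1ccccc1SC1CC/C(C)=C/[C@@H]2OC(=O)[C@@H](C)[C@@H]2[C@@H](O[Si](C)(C)C(C)(C)C)C(=O)C1C
F2 | step 10 | sulfoxide of F1 | c1ccccc1S(=O)C1CC/C(C)=C/[C@@H]2OC(=O)[C@@H](C)[C@@H]2[C@@H](O[Si](C)(C)C(C)(C)C)C(=O)C1C
F3 | step 8 | ring-opened form of 10: C6 triethylsilyl ether, triethylsilyl ester, enone and C8 silyl ether unchanged | CC1=C[C@H](O[Si](CC)(CC)CC)[C@H]([C@H](C)C(=O)O[Si](CC)(CC)CC)[C@@H](O[Si](C)(C)C(C)(C)C)C1=O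
F4 | step 8 | aldol adduct from F3: C5 isopropenyl, C10 methyl and 1-hydroxy-2-(phenylseleno)ethyl, both carbinol epimers | OC(C[Se]c2ccccc2)[C@@]1(C)C(=O)[C@H](O[Si](C)(C)C(C)(C)C)[C@@H]([C@H](C)C(=O)O[Si](CC)(CC)CC)[C@@H](O[Si](CC)(CC)CC)[C@@H]1C(C)=C
F5 | step 8 | divinyl ketone from F4, ring-opened silylated form of 18 | C=C[C@@]1(C)C(=O)[C@H](O[Si](C)(C)C(C)(C)C)[C@@H]([C@H](C)C(=O)O[Si](CC)(CC)CC)[C@@H](O[Si](CC)(CC)CC)[C@@H]1C(C)=C
F6 | step 11 | trans-1,10-epoxy-8-(tert-butyldimethylsilyloxy)-9-oxogermacr-4-en-6,12-olide | C[C@@]12O[C@H]1CC/C(C)=C/[C@@H]3OC(=O)[C@@H](C)[C@@H]3[C@@H](O[Si](C)(C)C(C)(C)C)C2=O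
F7 | step 11 | 1-hydroxy-8-(tert-butyldimethylsilyloxy)-9-oxogermacr-4-en-6,12-olide, stereocentres as in 20 | O[C@H]1CC/C(C)=C/[C@@H]2OC(=O)[C@@H](C)[C@@H]2[C@@H](O[Si](C)(C)C(C)(C)C)C(=O)[C@H]1C
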